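**Assumption:** the target has no stereocentre and no configurationally stable axis, so it is achiral; "single enantiomer" needs no stereocontrol and all SMILES carry no stereodescriptors.

**Retrosynthetic overview**
1. Target ⇐ hydrogenolysis of its 4,4''-bis(benzyl ether).
2. Key disconnection (C–O): both ring C–OBz bonds cut at once ⇒ a 3,6-diaryl-1,2-benzoquinone plus dibenzoyl peroxide; the quinone oxygens become the free catechol (redox-neutral, new).
3. o-Quinone ⇐ ortho C–H oxygenation (C–O) of a 2,5-diarylphenol with IBX.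
4. 2,5-Diarylphenol ⇐ double Suzuki coupling of 2,5-dibromophenol with 4-(benzyloxy)phenylboronic acid.
5. No ring is constructed: all five benzene rings are bought; only the central one passes through a quinone and is re-aromatised.

**Step 1**
Reactants: 1 2,5-dibromophenol; 2 4-(benzyloxy)phenylboronic acid
Product: 3 2,5-bis[4-(benzyloxy)phenyl]phenol
Conditions: 2 (2.5 equiv), Pd(dppf)Cl2 (3 mol %), K2CO3 (4 equiv), dioxane/H2O 4:1, 90 °C
Reagents that add atoms: none
Why: Double Suzuki–Miyaura coupling, which tolerates the free phenol and the benzyl ethers and joins the three rings in one operation; no stereocentre is formed.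

**Step 2**
Reactants: 3 2,5-bis[4-(benzyloxy)phenyl]phenol
Product: 4 3,6-bis[4-(benzyloxy)phenyl]cyclohexa-3,5-diene-1,2-dione
Conditions: IBX (1.1 equiv), DMF, 0 °C → rt, dark; used at once
Reagents that add atoms: IBX (2-iodoxybenzoic acid), O=C1OI(=O)(O)c2ccccc12
Why: IBX-mediated regioselective phenol-to-o-quinone oxidation, in which the phenol binds iodine(V) and oxygen is delivered intramolecularly to the only free ortho carbon (C6), giving an o-quinone whose two α-positions are aryl-blocked so it does not dimerise; no stereocentre is formed.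

**Step 3**
Reactants: 4 3,6-bis[4-(benzyloxy)phenyl]cyclohexa-3,5-diene-1,2-dione; 5 dibenzoyl peroxide
Product: 8 3,6-bis[4-(benzyloxy)phenyl]-4,5-dihydroxy-1,2-phenylene dibenzoate, via monobenzoyloxy catechol 6 (not isolated), via monobenzoyloxy o-quinone 7 (not isolated)
Conditions: 5 (1.05 equiv, added over 2 h), n-Bu4N+ PhCO2– (20 mol %), PhCO2H (20 mol %), 4 Å MS, MeCN/CH2Cl2 1:1, 0 °C → rt, Ar, dark
Reagents that add atoms: none
Why: Proposed new method: benzoate-relay, redox-neutral vicinal dibenzoyloxylation of an o-quinone — "naked" benzoate adds 1,4 to C4 of 4 and the adduct tautomerises to catechol 6, peroxide 5 dehydrogenates 6 to the more electrophilic acyloxy-quinone 7 while returning two benzoates, and a second benzoate adds at C5 (the only remaining position that can re-aromatise, C3/C6 being aryl-blocked) to give 8, so that net 4 + 5 → 8 forms both aryl C–O bonds with no by-product and the electron-poorer product catechol is not re-oxidised by 4; the closest known reactions are the NaIO3/MeOH oxidative 4,5-dimethoxylation of catechols via o-quinones, the Thiele–Winter acetoxylation of quinones and the ortho-benzoyloxylation of phenols by diacyl peroxides; no stereocentre is formed.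

**Step 4**
Reactants: 8 3,6-bis[4-(benzyloxy)phenyl]-4,5-dihydroxy-1,2-phenylene dibenzoate
Product: 9 4,5-dihydroxy-3,6-bis(4-hydroxyphenyl)-1,2-phenylene dibenzoate (CNP0216579.0)
Conditions: H2 (1 atm), 10% Pd/C, THF/EtOAc, AcOH (cat.), rt
Reagents that add atoms: none
Why: Hydrogenolysis of the two aryl benzyl ethers, to which aryl benzoates and the catechol are inert in a non-nucleophilic solvent; neither benzoate has a neighbouring OH, so no acyl migration can occur, and any over-oxidised quinone form of 8 is reduced back to the catechol; no stereocentre is involved.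

**Compound list**
1 | 2,5-dibromophenol | Oc1cc(Br)ccc1Br | starting material
2 | 4-(benzyloxy)phenylboronic acid | OB(O)c1ccc(OCc2ccccc2)cc1 | starting material
3 | 2,5-bis[4-(benzyloxy)phenyl]phenol | Oc1cc(-c2ccc(OCc3ccccc3)cc2)ccc1-c1ccc(OCc2ccccc2)cc1 | intermediate
4 | 3,6-bis[4-(benzyloxy)phenyl]cyclohexa-3,5-diene-1,2-dione | O=C1C(=O)C(-c2ccc(OCc3ccccc3)cc2)=CC=C1-c1ccc(OCc2ccccc2)cc1 | intermediate
5 | dibenzoyl peroxide | O=C(OOC(=O)c1ccccc1)c1ccccc1 | starting material
6 | 2,5-bis[4-(benzyloxy)phenyl]-3,4-dihydroxyphenyl benzoate (monobenzoyloxy catechol) | O=C(Oc1cc(-c2ccc(OCc3ccccc3)cc2)c(O)c(O)c1-c1ccc(OCc2ccccc2)cc1)c1ccccc1 | intermediate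
7 | 2,5-bis[4-(benzyloxy)phenyl]-3,4-dioxocyclohexa-1,5-dien-1-yl benzoate (monobenzoyloxy o-quinone) | O=C(OC1=C(-c2ccc(OCc3ccccc3)cc2)C(=O)C(=O)C(-c2ccc(OCc3ccccc3)cc2)=C1)c1ccccc1 | intermediate
8 | 3,6-bis[4-(benzyloxy)phenyl]-4,5-dihydroxy-1,2-phenylene dibenzoate | O=C(Oc1c(OC(=O)c2ccccc2)c(-c2ccc(OCc3ccccc3)cc2)c(O)c(O)c1-c1ccc(OCc2ccccc2)cc1)c1ccccc1 | intermediate
9 | 4,5-dihydroxy-3,6-bis(4-hydroxyphenyl)-1,2-phenylene dibenzoate | O=C(Oc1c(OC(=O)c2ccccc2)c(-c2ccc(O)cc2)c(O)c(O)c1-c1ccc(O)cc1)c1ccccc1 | target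

**Total step count:** 4. **Longest linear sequence:** 4 steps (1 → 3 → 4 → 8 → 9).

**Steps most likely to fail**

Step 3 (the proposed relay dibenzoyloxylation). Benzoate may be too weak a Michael donor, peroxide-derived peracid could cleave the quinone, and over-oxidation is possible. The fallback uses known chemistry only; it sets out from 4 and comes back to the route at 9. Quinone 4 is treated with NaIO3 in MeOH/CH2Cl2 at rt, the known oxidative 4,5-dialkoxylation of o-quinones, to give 3,6-bis[4-(benzyloxy)phenyl]-4,5-dimethoxycyclohexa-3,5-diene-1,2-dione F1. Reductive benzoylation (Zn dust, BzCl, pyridine, CH2Cl2) then gives 3,6-bis[4-(benzyloxy)phenyl]-4,5-dimethoxy-1,2-phenylene dibenzoate F2. BBr3 (CH2Cl2, −78 → 0 °C) cleaves the two methyl and the two benzyl ethers and leaves the aryl benzoates, giving 9 directly. In this variant the esters sit on the former quinone oxygens and the free catechol on the newly introduced ones; because of the symmetry of the target this is the same compound.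

Step 2 (IBX oxygenation). The risks are sluggish reaction of a phenol without strong donors, para-oxidation, and loss of the sensitive quinone on work-up. The fallback sets out from 3 and comes back at 4. ortho-Selective formylation (MgCl2, Et3N, paraformaldehyde, MeCN, reflux) gives 2-hydroxy-3,6-bis[4-(benzyloxy)phenyl]benzaldehyde F3. Dakin oxidation (H2O2, NaOH, THF/H2O) gives 3,6-bis[4-(benzyloxy)phenyl]benzene-1,2-diol F4. Oxidation with Ag2O (Et2O/CH2Cl2, MgSO4, rt) gives 4.

Step 1 (double Suzuki on the free bromophenol). Under base the C2–Br ortho to the phenoxide is deactivated towards oxidative addition, so mono-coupled material that is hard to separate may persist. The fallback sets out from 1 and comes back at 3. MOMCl and iPr2NEt in CH2Cl2 give 1,4-dibromo-2-(methoxymethoxy)benzene F5. Double Suzuki coupling with 2 (Pd(PPh3)4, K2CO3, toluene/EtOH/H2O, 85 °C) gives 4,4''-bis(benzyloxy)-2'-(methoxymethoxy)-1,1':4',1''-terphenyl F6. 3 M aq. HCl in THF at 50 °C removes the acetal and keeps the benzyl ethers, giving 3.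

**Further compounds**
F1 | step 3 | 3,6-bis[4-(benzyloxy)phenyl]-4,5-dimethoxycyclohexa-3,5-diene-1,2-dione | COC1=C(-c2ccc(OCc3ccccc3)cc2)C(=O)C(=O)C(-c2ccc(OCc3ccccc3)cc2)=C1OC
F2 | step 3 | 3,6-bis[4-(benzyloxy)phenyl]-4,5-dimethoxy-1,2-phenylene dibenzoate | COc1c(OC)c(-c2ccc(OCc3ccccc3)cc2)c(OC(=O)c2ccccc2)c(OC(=O)c2ccccc2)c1-c1ccc(OCc2ccccc2)cc1
F3 | step 2 | 2-hydroxy-3,6-bis[4-(benzyloxy)phenyl]benzaldehyde | O=Cc1c(O)c(-c2ccc(OCc3ccccc3)cc2)ccc1-c1ccc(OCc2ccccc2)cc1
F4 | step 2 | 3,6-bis[4-(benzyloxy)phenyl]benzene-1,2-diol | Oc1c(O)c(-c2ccc(OCc3ccccc3)cc2)ccc1-c1ccc(OCc2ccccc2)cc1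
F5 | step 1 | 1,4-dibromo-2-(methoxymethoxy)benzene | COCOc1cc(Br)ccc1Br
F6 | step 1 | 4,4''-bis(benzyloxy)-2'-(methoxymethoxy)-1,1':4',1''-terphenyl | COCOc1cc(-c2ccc(OCc3ccccc3)cc2)ccc1-c1ccc(OCc2ccccc2)cc1
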